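**Retrosynthetic overview**
1. Target 20 comes from ketol 18 by functional-group changes only: C7-acetyl to isopropenyl by methylenation, then C8-OH to ketone.
2. Key step, which closes ring B second: H-atom transfer to an exocyclic CH2 creates the C14 methyl and a tertiary C5 radical. That radical closes 6-endo on a tethered enone, forming C5–C6, the quaternary centre and the trans-decalin.
3. The tether comes from but-3-en-2-one (C6, C7, C11, C12; Baylis–Hillman, C7–C8) and 1,3-dithiane (C8; Felkin addition to the C9 aldehyde). Each ester is put on as soon as its OH appears.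
4. Ring A is made first, by an enantioselective Diels–Alder reaction of the silyl dienol ether of pent-1-en-3-one (C1–C4, C15) with ethyl buta-2,3-dienoate (C14, C5, C10, C9).

Assumption: eremophilane numbering is used for every compound (ring A C1–C5 and C10, ring B C5–C10, C14 on C5, C15 on C4, C11–C13 side chain), and α is the face of H-10. The C8 carbinol in 17–19 is carried as both epimers because it is destroyed in step 11. The catalyst enantiomer in step 2 is the one that gives 4 as drawn.

**Step 1**
Reactants: 1 pent-1-en-3-one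
Product: 2 (Z)-3-(tert-butyldimethylsilyloxy)penta-1,3-diene
Conditions: TBSOTf, Et3N, Et2O, 0 °C
Reagents that add atoms: tert-butyldimethylsilyl triflate, CC(C)(C)[Si](C)(C)OS(=O)(=O)C(F)(F)F
Why: Soft enolisation to a silyl dienol ether gives the favoured Z enol ether, which places the methyl group "outside" in the s-cis diene.

**Step 2**
Reactants: 2 (Z)-3-(tert-butyldimethylsilyloxy)penta-1,3-diene; 3 ethyl buta-2,3-dienoate
Product: 4 ring-A ester (4R,10R)
Conditions: o-tolyl oxazaborolidine·Tf2NH (20 mol %), CH2Cl2, −78 to −40 °C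
Reagents that add atoms: none
Why: In this enantioselective Lewis-acid-catalysed Diels–Alder reaction, an extension of the acrylate cases to an allenoate, the nucleophilic terminus C4 bonds to the central allene carbon ("para" rule), the endo ester and the outside methyl end up cis (C4-Me and C10-CO2Et both β), and the chiral cation shields one face of the bound allenoate, which fixes C4 and C10.

**Step 3**
Reactants: 4 ring-A ester; 5 1,3-dithiane
Product: 8 dithianyl carbinol (9S), via 2-lithio-1,3-dithiane 6 (not isolated), via ring-A aldehyde 7 (not isolated)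
Conditions: 5, n-BuLi, THF, −30 °C; separately 4, DIBAL-H, toluene, −78 °C; combine at −78 to −40 °C; Rochelle salt
Reagents that add atoms: none
Why: Partial ester reduction is followed by Corey–Seebach dithiane addition, so the β,γ-unsaturated aldehyde is trapped cold before it can conjugate, and Felkin–Anh attack anti to the alkenyl carbon C5 gives the C1/OH-syn carbinol (9S).

**Step 4**
Reactants: 8 dithianyl carbinol; 9 tigloyl chloride
Product: 10 C9 tiglate
Conditions: Et3N, DMAP (cat.), CH2Cl2, 0 °C to rt
Reagents that add atoms: none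
Why: DMAP-catalysed acylation of the only free hydroxyl installs the final C9 ester with retention, and the silyl enol ether and dithiane are inert.

**Step 5**
Reactants: 10 C9 tiglate
Product: 12 C3 alcohol (3R), via β,γ-unsaturated ketone 11 (not isolated)
Conditions: HF·pyridine/pyridine, THF, 0 °C; then MeOH, NaBH4 (excess), −78 °C
Reagents that add atoms: none
Why: Buffered fluoride desilylation followed by immediate borohydride reduction avoids conjugation of the enone, and axial hydride attack on the chair locked by the diequatorial C4-Me and C10 side chain gives the equatorial 3α-OH, trans to C4-Me.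

**Step 6**
Reactants: 12 C3 alcohol; 13 3-methylbut-2-enoic acid
Product: 14 diester dithiane
Conditions: DIC, DMAP, CH2Cl2, 0 °C to rt
Reagents that add atoms: none
Why: Steglich esterification installs the senecioate with retention and avoids the vinylketene deconjugation seen with the acid chloride and amine bases.

**Step 7**
Reactants: 14 diester dithiane
Product: 15 α-tigloyloxy aldehyde
Conditions: MeI, CaCO3, MeCN–H2O 9:1, 40 °C
Reagents that add atoms: water, O
Why: Alkylative dithiane hydrolysis is neutral and non-oxidising, so the alkenes, both esters and the C9 centre are untouched.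

**Step 8**
Reactants: 15 α-tigloyloxy aldehyde; 16 but-3-en-2-one
Product: 17 Baylis–Hillman adduct
Conditions: DABCO (0.3 equiv), 16 (3 equiv), dioxane–H2O, 0 °C to rt
Reagents that add atoms: none
Why: The Morita–Baylis–Hillman reaction of the activated α-acyloxy aldehyde forms C7–C8 and tethers the acceptor, and the new C8 carbinol centre is irrelevant because it is oxidised in step 11.

**Step 9 (key step)**
Reactants: 17 Baylis–Hillman adduct
Product: 18 trans-decalin ketol
Conditions: Fe(acac)3 (0.3 equiv), PhSiH3, EtOH, 60 °C, 0.01 M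
Reagents that add atoms: none
Why: In this MHAT-initiated intramolecular Giese reaction (reductive olefin coupling), Fe–H gives H• to the electron-neutral exocyclic CH2 (the new C14 methyl), the nucleophilic tertiary C5 radical closes 6-endo on the CH2 terminus of the acetyl-activated alkene through the chair that keeps C9-OTig equatorial (the cis-decalin chair would put that ester axial and syn to the new methyl), so C6 ends trans to C9 with cis-dimethyl and a trans-decalin (5R), reduction and protonation of the C7 radical leave the epimerisable acetyl equatorial (7α), and the hindered electron-poor tiglate and senecioate alkenes are slow H-atom acceptors.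

**Step 10**
Reactants: 18 trans-decalin ketol
Product: 19 isopropenyl alcohol
Conditions: Zn, CH2Br2, TiCl4 (Lombardo reagent), THF–CH2Cl2, 0 °C to rt
Reagents that add atoms: dibromomethane, BrCBr
Why: The non-basic Takai–Oshima–Lombardo methylenation is selective for the ketone over the esters and avoids retro-aldol, C7 epimerisation and alkoxide-driven acyl migration, so C7 is now fixed (7S).

**Step 11**
Reactants: 19 isopropenyl alcohol
Product: 20 target
Conditions: Dess–Martin periodinane, CH2Cl2, 0 °C to rt
Reagents that add atoms: none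
Why: Dess–Martin oxidation converts both C8 epimers into the ketone under near-neutral conditions, so the β,γ-unsaturated ketone does not conjugate and C7 and C9 stay equatorial.

**Compound list**
1 | pent-1-en-3-one | C=CC(=O)CC | starting material
2 | (Z)-3-(tert-butyldimethylsilyloxy)penta-1,3-diene | C=C/C(O[Si](C)(C)C(C)(C)C)=C/C | intermediate
3 | ethyl buta-2,3-dienoate | C=C=CC(=O)OCC | starting material
4 | ethyl (1R,5R)-4-(tert-butyldimethylsilyloxy)-5-methyl-6-methylidenecyclohex-3-ene-1-carboxylate | C=C1[C@@H](C)C(O[Si](C)(C)C(C)(C)C)=CC[C@H]1C(=O)OCC | intermediate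
5 | 1,3-dithiane | C1CSCSC1 | starting material
6 | 2-lithio-1,3-dithiane (not isolated) | [Li]C1SCCCS1 | intermediate
7 | (1R,5R)-4-(tert-butyldimethylsilyloxy)-5-methyl-6-methylidenecyclohex-3-ene-1-carbaldehyde (not isolated) | C=C1[C@@H](C)C(O[Si](C)(C)C(C)(C)C)=CC[C@H]1C=O | intermediate
8 | (S)-(1,3-dithian-2-yl)[(1R,5R)-4-(tert-butyldimethylsilyloxy)-5-methyl-6-methylidenecyclohex-3-en-1-yl]methanol | C=C1[C@@H](C)C(O[Si](C)(C)C(C)(C)C)=CC[C@H]1[C@H](O)C1SCCCS1 | intermediate
9 | (E)-2-methylbut-2-enoyl chloride (tigloyl chloride) | C/C=C(\C)C(=O)Cl | starting material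
10 | (E)-2-methylbut-2-enoate (tiglate) of 8 | C=C1[C@@H](C)C(O[Si](C)(C)C(C)(C)C)=CC[C@H]1[C@H](OC(=O)/C(C)=C/C)C1SCCCS1 | intermediate
11 | (S)-(1,3-dithian-2-yl)[(1R,3R)-3-methyl-2-methylidene-4-oxocyclohexyl]methyl tiglate (not isolated) | C=C1[C@@H](C)C(=O)CC[C@H]1[C@H](OC(=O)/C(C)=C/C)C1SCCCS1 | intermediate
12 | (S)-(1,3-dithian-2-yl)[(1R,3R,4R)-4-hydroxy-3-methyl-2-methylidenecyclohexyl]methyl tiglate | C=C1[C@@H](C)[C@H](O)CC[C@H]1[C@H](OC(=O)/C(C)=C/C)C1SCCCS1 | intermediate
13 | 3-methylbut-2-enoic acid (senecioic acid) | CC(C)=CC(=O)O | starting material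
14 | 3-methylbut-2-enoate (senecioate) of 12 | C=C1[C@@H](C)[C@H](OC(=O)C=C(C)C)CC[C@H]1[C@H](OC(=O)/C(C)=C/C)C1SCCCS1 | intermediate
15 | (1S)-1-[(1R,3R,4R)-3-methyl-4-(3-methylbut-2-enoyloxy)-2-methylidenecyclohexyl]-2-oxoethyl tiglate | C=C1[C@@H](C)[C@H](OC(=O)C=C(C)C)CC[C@H]1[C@H](OC(=O)/C(C)=C/C)C=O | intermediate
16 | but-3-en-2-one | C=CC(C)=O | starting material
17 | Baylis–Hillman adduct: 15 carrying CH(OH)–C(=CH2)–C(=O)CH3 in place of CHO (9S; C8 both epimers) | C=C1[C@@H](C)[C@H](OC(=O)C=C(C)C)CC[C@H]1[C@H](OC(=O)/C(C)=C/C)C(O)C(=C)C(C)=O | intermediate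
18 | (3R,4R,5R,7R,9S,10R)-7α-acetyl-8-hydroxy-4β,5β-dimethyl-3α-senecioyloxy-9α-tigloyloxy-trans-decalin (C8 both epimers) | CC(=O)[C@@H]1C[C@]2(C)[C@@H](C)[C@H](OC(=O)C=C(C)C)CC[C@H]2[C@H](OC(=O)/C(C)=C/C)C1O | intermediate
19 | (3R,4R,5R,7S,9S,10R)-3α-senecioyloxy-9α-tigloyloxyeremophil-11-en-8-ol (C8 both epimers) | C=C(C)[C@@H]1C[C@]2(C)[C@@H](C)[C@H](OC(=O)C=C(C)C)CC[C@H]2[C@H](OC(=O)/C(C)=C/C)C1O | intermediate
20 | (3R,4R,5R,7S,9S,10R)-3α-senecioyloxy-9α-tigloyloxy-10αH-eremophil-11-en-8-one | C=C(C)[C@@H]1C[C@]2(C)[C@@H](C)[C@H](OC(=O)C=C(C)C)CC[C@H]2[C@H](OC(=O)/C(C)=C/C)C1=O | target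

**Total steps:** 11. **Longest linear sequence:** 11 (1 → 20).

**Three steps most likely to fail**

Step 9. The risks are H-atom transfer to the enone instead of the exocyclic alkene, and an insufficient trans/cis ratio. The fallback sets out from 17 and returns at 18, and it generates the same C5 radical without any metal hydride. m-CPBA epoxidises the only electron-rich alkene to give the spiro-epoxide F1. Cp2TiCl (from Cp2TiCl2 and Zn) opens F1 to the β-titanoxy tertiary radical, which closes 6-endo to the 14-hydroxy ketol F2. The primary alcohol is converted with thiocarbonyldiimidazole into the imidazolylthiocarbonate F3. Barton–McCombie reduction (Bu3SnH, AIBN) turns CH2O into the C14 methyl and gives 18.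

Step 8. The risks are amine-induced C9 epimerisation, C9-to-C8 acyl migration, and dimerisation of 16. The fallback sets out from 15 and 16 and returns at 17. Compound 16 is brominated and dehydrobrominated (Br2, then Et3N) to 3-bromobut-3-en-2-one F4. A Nozaki–Hiyama–Kishi addition (CrCl2, cat. NiCl2, DMF) of its alkenylchromium species to 15 forms the same C7–C8 bond with no amine base present.

Step 2. The risk is low ee or low turnover with an ester dienophile. The fallback sets out from 2 and returns at 7. Commercial buta-2,3-dien-1-ol is oxidised with MnO2 to buta-2,3-dienal F5. This enal is the better-binding dienophile class for oxazaborolidinium catalysis. Its Diels–Alder reaction with 2 gives aldehyde 7 directly, and 7 is treated with 6 as in step 3 without DIBAL-H.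

**Further compounds**
F1 | step 9 | spiro-epoxide of 17 (C5–C14 oxirane, either epimer) | O1CC12[C@@H](C)[C@H](OC(=O)C=C(C)C)CC[C@H]2[C@H](OC(=O)/C(C)=C/C)C(O)C(=C)C(C)=O
F2 | step 9 | 14-hydroxy analogue of 18 | CC(=O)[C@@H]1C[C@]2(CO)[C@@H](C)[C@H](OC(=O)C=C(C)C)CC[C@H]2[C@H](OC(=O)/C(C)=C/C)C1O
F3 | step 9 | 14-O-(imidazol-1-ylthiocarbonyl) derivative of F2 | CC(=O)[C@@H]1C[C@]2(COC(=S)n3ccnc3)[C@@H](C)[C@H](OC(=O)C=C(C)C)CC[C@H]2[C@H](OC(=O)/C(C)=C/C)C1O
F4 | step 8 | 3-bromobut-3-en-2-one | C=C(Br)C(C)=O
F5 | step 2 | buta-2,3-dienal | C=C=CC=O
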